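**Assumption:** the target SMILES carries no stereodescriptors (no stereocentres, and the 8,8''-axis is unspecified), so the route targets the constitution as drawn and delivers it as the axial racemate.

## Retrosynthetic overview

1. The usual first choice would be a Suzuki/Ullmann union of two differently protected 8-halo/8-boryl flavone halves; this route avoids it.
2. Instead, the 7-OMe/7''-OH pair is traced back to a 7,7''-O–CH2–O bridge (a dibenzo[1,3]dioxepine). Reductive C–O cleavage of that bridge turns the tether carbon into the methyl group and desymmetrises the dimer in one step.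
3. The 8–8'' bond is made by intramolecular dehydrogenative (FeCl3) phenol coupling of a bis(flavon-7-yloxy)methane, para to each 5-OH.
4. The tethered dimer comes from two molecules of 4'-O-acetylapigenin and CH2I2; the monomer comes from apigenin in two steps.
5. No ring of the flavone skeleton is built; the only ring formed is the temporary seven-membered dioxepine, which is then opened.

## Route

**Step 1**
Reactants: 1, apigenin (5,7-dihydroxy-2-(4-hydroxyphenyl)chromen-4-one); 2, acetic anhydride
Product: 3, 7,4'-di-O-acetylapigenin (5-OH free)
Conditions: Ac2O (2.2 equiv), pyridine, 0 °C → rt, no DMAP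
Reagents that add atoms: acetic anhydride, CC(=O)OC(C)=O
Why: Selective O-acylation; the 5-OH is hydrogen-bonded to the C4 carbonyl and is not acetylated under mild, DMAP-free conditions.

**Step 2**
Reactants: 3, 7,4'-di-O-acetylapigenin
Product: 4, 4'-O-acetylapigenin (5,7-dihydroxy)
Conditions: PhSH (1.5 equiv), imidazole (0.5 equiv), NMP, 0 °C → rt
Reagents that add atoms: none
Why: Regioselective thiolate/imidazole acyl transfer (7-O-deacylation of acylated flavones); the 7-acetate is the most electrophilic ester because the 7-oxide is a vinylogous carboxylate.

**Step 3**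
Reactants: 4, 4'-O-acetylapigenin (2 equiv); 5, diiodomethane (1 equiv)
Product: 6, bis{[2-(4-acetoxyphenyl)-5-hydroxy-4-oxo-4H-chromen-7-yl]oxy}methane
Conditions: CH2I2, K2CO3 (2.2 equiv), dry DMF, 40 °C
Reagents that add atoms: diiodomethane, ICI (supplies the CH2)
Why: Double Williamson etherification; only the 7-OH is ionised and alkylated (5-OH is chelated), and the intermediate ArOCH2I is far more reactive than CH2I2, so the symmetrical formal forms.

**Step 4**
Reactants: 6, the bis(flavonyloxy)methane
Product: 7, 4',4'''-di-O-acetyl-7,7''-O,O-methylene-cupressuflavone (8,8''-linked biflavone with the 7-O and 7''-O bridged by CH2; 5,5''-OH free; racemic)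
Conditions: anhydrous FeCl3 (5 equiv, optionally on SiO2), 1,4-dioxane, 80 °C, 5 mM
Reagents that add atoms: none
Why: Proposed new method: each Fe(III)-chelated 5-OH/4-C=O unit is oxidised to a phenoxyl radical with highest spin density at C8 (para to OH, and less hindered than C6 beside the Fe chelate), and the tether makes the para–para C8–C8'' coupling intramolecular; the closest known reaction is the intermolecular FeCl3 oxidative phenol coupling of 5-hydroxy-7-alkoxyflavones to 8,8''-biflavones, together with tether-directed oxidative biaryl couplings.

**Step 5**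
Reactants: 7, the methylene-bridged biflavone
Product: 8, 4',4'''-di-O-acetylcupressuflavone 7-methyl ether (7-OMe on one half, 7''-OH on the other)
Conditions: Et3SiH (10 equiv), TMSI (4 equiv), CH2Cl2, −40 → 0 °C; then MeOH, aq. NaHCO3/Na2S2O3
Reagents that add atoms: none (hydride from Et3SiH, proton on work-up)
Why: Proposed new method: silylation of one flavone C4=O makes its 7-oxygen a vinylogous leaving group, iodide opens the strained dioxepine at CH2 to ArOCH2I plus ArOSiMe3, and the iodomethyl ether/oxocarbenium is reduced by Et3SiH to ArOCH3, while Et3SiH is too weak a hydride donor to reduce the strongly stabilised silyloxyflavylium core; C2 symmetry makes either C–O cleavage give the same product, and the closest known reactions are silane/Lewis-acid (Et3SiH–I2, Et3SiH–TMSOTf) reductive ring-opening of cyclic acetals to ethers and halosilane/haloborane cleavage of aryl formals via halomethyl ethers.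

**Step 6**
Reactants: 8, the di-O-acetyl 7-methyl ether
Product: 9, cupressuflavone 7-methyl ether (target)
Conditions: K2CO3, MeOH/THF, rt, Ar; then 1 M HCl
Reagents that add atoms: none
Why: Zemplén-type methanolysis of the two aryl acetates; the aryl methyl ether, flavone rings and biaryl are inert.

## Compound list

1 | Apigenin | O=c1cc(-c2ccc(O)cc2)oc2cc(O)cc(O)c12 | starting material
2 | Acetic anhydride | CC(=O)OC(C)=O | starting material
3 | 7,4'-Di-O-acetylapigenin | CC(=O)Oc1ccc(cc1)-c1cc(=O)c2c(O)cc(OC(C)=O)cc2o1 | intermediate
4 | 4'-O-Acetylapigenin | CC(=O)Oc1ccc(cc1)-c1cc(=O)c2c(O)cc(O)cc2o1 | intermediate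
5 | Diiodomethane | ICI | starting material
6 | Bis{[2-(4-acetoxyphenyl)-5-hydroxy-4-oxochromen-7-yl]oxy}methane | CC(=O)Oc1ccc(cc1)-c1cc(=O)c2c(O)cc(OCOc3cc(O)c4c(=O)cc(-c5ccc(OC(C)=O)cc5)oc4c3)cc2o1 | intermediate
7 | 4',4'''-Di-O-acetyl-7,7''-O,O-methylene-cupressuflavone (racemic) | CC(=O)Oc1ccc(cc1)-c1cc(=O)c2c(O)cc3OCOc4cc(O)c5c(=O)cc(-c6ccc(OC(C)=O)cc6)oc5c4-c3c2o1 | intermediate
8 | 4',4'''-Di-O-acetylcupressuflavone 7-methyl ether | COc1cc(O)c2c(=O)cc(-c3ccc(OC(C)=O)cc3)oc2c1-c1c(O)cc(O)c2c(=O)cc(-c3ccc(OC(C)=O)cc3)oc12 | intermediate
9 | Cupressuflavone 7-methyl ether | COc1cc(O)c2c(=O)cc(-c3ccc(O)cc3)oc2c1-c1c(O)cc(O)c2c(=O)cc(-c3ccc(O)cc3)oc12 | target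

## Summary

Total steps: 6. Longest linear sequence: 6 (two copies of 4 converge in Step 3).

Steps most likely to fail, each with a fallback that changes the approach:

1. **Step 5, reductive tether-to-methyl opening.** Risks are incomplete opening, demethylation of the new OMe, or Friedel–Crafts side reactions. Fallback: open the formal by SN2 with NaSPh to give the 7-O-CH2SPh / 7''-OH compound, then desulfurise reductively (Raney Ni or Bu3SnH/AIBN) to the 7-OMe; the acetates are lost at the thiolate stage, which is harmless.
2. **Step 4, FeCl3 dehydrogenative coupling.** Risks are C6 versus C8 regiochemistry (6,6''- and 6,8''-coupling also give seven-membered rings), low conversion, or Lewis-acid cleavage of the formal. Fallback: drop the C–H/C–H coupling, cap the 5-OH, iodinate C8 of the monomer, form the same formal tether, and close the 8–8'' bond by intramolecular Ni(0)- or Cu-mediated reductive Ullmann coupling.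
3. **Step 3, formal formation in the presence of the 4'-acetate.** Risk is acyl migration to the 7-oxide followed by 4'-O-alkylation. Fallback: build 4'-O-benzylapigenin de novo (phloroacetophenone polyanion with LiHMDS plus 4-benzyloxybenzoyl chloride, then acid cyclodehydration), carry the benzyl ether through the same tether/coupling/opening sequence, and finish by hydrogenolysis.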